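**Plan**
Ring numbering: C1 (OH), C2 (H), C3 (heptadecyl), C4 (OMe), C5 (OMe), C6 (H). The C4–O bond is traced back to a C4 acetyl group (Baeyer–Villiger), and the benzene ring is then cut at C2–C3 and C4–C5.
The enabling feature is the meta pair of differentiated oxygens on the benzene ring (free OH at C1, OMe at C5). It maps onto a diene C5–C6–C1–C2 with a ketene dimethyl acetal at C5 and a silyl enol ether at C1; the adjacent C3 (chain) and C4 (oxygen via acyl) come from an ynone.
Forward: octadecanal is homologated to henicos-3-yn-2-one, so the chain is in place before the ring exists; acetyl chloride and 1,1-dichloroethene give the diene. The only ring arises in one Diels–Alder/aromatisation event, followed by O-benzylation, acetyl-to-oxygen exchange, O-methylation and debenzylation.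
The target has no stereocentre; the one selectivity needed is the regiochemistry of the cycloaddition, set by the matched polarisation of diene and ynone.

Key step: step 6

Assumption: octadecanal oligomerises and air-oxidises on storage, so it is taken as freshly purified commercial material; diene 11 is hydrolytically labile and is used freshly distilled.

**Route**

Step 1
Reactants: 1 octadecanal
Product: 2 1,1-dibromononadec-1-ene
Conditions: CBr4, PPh3, CH2Cl2, 0 °C; hexane trituration, filtration through silica
Reagents that add atoms: carbon tetrabromide, BrC(Br)(Br)Br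
Why: First stage of the Corey–Fuchs homologation, in which the ylide Ph3P=CBr2 formed from CBr4 and PPh3 undergoes a Wittig olefination with the unhindered aliphatic aldehyde.

Step 2
Reactants: 2 1,1-dibromononadec-1-ene, 3 N-methoxy-N-methylacetamide
Product: 5 henicos-3-yn-2-one, via nonadec-1-yn-1-yllithium 4 (not isolated)
Conditions: n-BuLi (2.1 equiv), THF, −78 to 0 °C; then 3, −78 to 0 °C; 1 M HCl quench
Reagents that add atoms: none
Why: Second stage of the Corey–Fuchs sequence (Li/Br exchange, elimination and deprotonation to the lithium acetylide) followed by a Weinreb ketone synthesis, whose chelated tetrahedral adduct should prevent over-addition.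

Step 3
Reactants: 6 acetyl chloride, 7 1,1-dichloroethene
Product: 9 4,4-dichlorobut-3-en-2-one, via 4,4,4-trichlorobutan-2-one 8 (not isolated)
Conditions: AlCl3 (1.1 equiv), CH2Cl2, 0 °C to rt; ice–water; steam distillation
Reagents that add atoms: none
Why: Darzens–Nenitzescu-type acylation of the alkene, in which the acylium ion adds to the CH2 terminus and chloride capture gives the trichloromethyl ketone, which should lose HCl from its acidic alpha position on steam distillation to give the conjugated dichloroenone.

Step 4
Reactants: 9 4,4-dichlorobut-3-en-2-one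
Product: 10 4,4-dimethoxybut-3-en-2-one
Conditions: NaOMe (2.1 equiv), MeOH, 0 °C to rt
Reagents that add atoms: sodium methoxide, C[O-].[Na+]
Why: Two successive addition–elimination events (nucleophilic vinylic substitution) at the beta carbon of this vinylogous acid chloride should replace both chlorides by methoxide.

Step 5
Reactants: 10 4,4-dimethoxybut-3-en-2-one
Product: 11 1,1-dimethoxy-3-(trimethylsilyloxy)buta-1,3-diene
Conditions: Me3SiCl, Et3N, ZnCl2 (cat.), PhMe, 40 °C; filtration, distillation under reduced pressure
Reagents that add atoms: chlorotrimethylsilane, C[Si](C)(C)Cl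
Why: Enol silylation of the methyl ketone, whose methyl group is the only enolisable position, under amine/ZnCl2 conditions standard for 2-silyloxydienes.

Step 6
Reactants: 11 1,1-dimethoxy-3-(trimethylsilyloxy)buta-1,3-diene, 5 henicos-3-yn-2-one
Product: 14 1-(2-heptadecyl-4-hydroxy-6-methoxyphenyl)ethan-1-one, via cyclohexa-1,4-diene cycloadduct 12 (not isolated), via aryl trimethylsilyl ether 13 (not isolated)
Conditions: 11 (2.5 equiv), PhMe, 90–110 °C, sealed vessel; then 1 M HCl, THF, rt
Reagents that add atoms: none
Why: This is a thermal, concerted but strongly asynchronous [4+2] cycloaddition of normal electron demand between the doubly donor-substituted diene and the acetyl-activated alkyne, the reaction type established for 1,1-dialkoxy-3-silyloxybutadienes with acetylenic ketones and esters as a route to resorcinol monoethers. The unsubstituted CH2 terminus of 11, which carries the largest donor coefficient, bonds to the chain-bearing beta carbon of the ynone (target C2–C3) and the acetal carbon bonds to the alpha carbon (target C4–C5). The six-membered carbocycle, the only ring of the target, therefore closes in the cycloaddition itself and needs no separate cyclisation. Cycloadduct 12 should aromatise by 1,4-elimination of methanol from the acetal carbon and the ring CH2 to give silyl ether 13, and dilute acid then cleaves the Si–O bond to phenol 14. No stereocentre is formed. The selectivity required is regiochemical (acetyl between chain and OMe, OH para to acetyl), and it is secured by pairing the most nucleophilic diene terminus with the most electrophilic alkyne carbon.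

Step 7
Reactants: 14 1-(2-heptadecyl-4-hydroxy-6-methoxyphenyl)ethan-1-one
Product: 15 1-[4-(benzyloxy)-2-heptadecyl-6-methoxyphenyl]ethan-1-one
Conditions: BnBr, K2CO3, DMF, rt
Reagents that add atoms: benzyl bromide, BrCc1ccccc1
Why: Williamson ether synthesis on the acidic para-acyl phenol, the only nucleophilic site, installs a group that withstands peracid, carbonate and methylation and leaves by hydrogenolysis.

Step 8
Reactants: 15 1-[4-(benzyloxy)-2-heptadecyl-6-methoxyphenyl]ethan-1-one
Product: 16 4-(benzyloxy)-2-heptadecyl-6-methoxyphenyl acetate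
Conditions: mCPBA (2 equiv), CF3CO2H (1 equiv), CH2Cl2, 0 °C to rt, dark
Reagents that add atoms: 3-chloroperoxybenzoic acid, OOC(=O)c1cccc(Cl)c1
Why: Baeyer–Villiger oxidation in which the electron-rich aryl group migrates in preference to methyl from the Criegee adduct, helped by the two ortho substituents that twist the acetyl group out of conjugation and make its carbonyl more electrophilic.

Step 9
Reactants: 16 4-(benzyloxy)-2-heptadecyl-6-methoxyphenyl acetate
Product: 18 5-(benzyloxy)-1-heptadecyl-2,3-dimethoxybenzene, via 4-(benzyloxy)-2-heptadecyl-6-methoxyphenol 17 (not isolated)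
Conditions: K2CO3, degassed MeOH–THF, rt; evaporation; then MeI, K2CO3, DMF, rt
Reagents that add atoms: iodomethane, CI
Why: Carbonate-mediated transesterification of the aryl acetate followed in the same flask by Williamson O-methylation of the phenoxide, so that the oxidation-prone electron-rich phenol is never handled in air.

Step 10
Reactants: 18 5-(benzyloxy)-1-heptadecyl-2,3-dimethoxybenzene
Product: 19 3-heptadecyl-4,5-dimethoxyphenol
Conditions: H2 (1 atm), 10% Pd/C, EtOAc–EtOH, rt
Reagents that add atoms: none
Why: Catalytic hydrogenolysis of the benzylic C–O bond should release the C1 phenol, since the aryl methyl ethers and the saturated chain are inert under these conditions.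

**Compound list**
1 | octadecanal | CCCCCCCCCCCCCCCCCC=O | starting material
2 | 1,1-dibromononadec-1-ene | CCCCCCCCCCCCCCCCCC=C(Br)Br | intermediate
3 | N-methoxy-N-methylacetamide | CON(C)C(C)=O | starting material
4 | nonadec-1-yn-1-yllithium | CCCCCCCCCCCCCCCCCC#C[Li] | intermediate
5 | henicos-3-yn-2-one | CCCCCCCCCCCCCCCCCC#CC(C)=O | intermediate
6 | acetyl chloride | CC(=O)Cl | starting material
7 | 1,1-dichloroethene | C=C(Cl)Cl | starting material
8 | 4,4,4-trichlorobutan-2-one | CC(=O)CC(Cl)(Cl)Cl | intermediate
9 | 4,4-dichlorobut-3-en-2-one | CC(=O)C=C(Cl)Cl | intermediate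
10 | 4,4-dimethoxybut-3-en-2-one | COC(OC)=CC(C)=O | intermediate
11 | 1,1-dimethoxy-3-(trimethylsilyloxy)buta-1,3-diene | COC(OC)=CC(=C)O[Si](C)(C)C | intermediate
12 | 1-[2-heptadecyl-6,6-dimethoxy-4-(trimethylsilyloxy)cyclohexa-1,4-dien-1-yl]ethan-1-one | CCCCCCCCCCCCCCCCCC1=C(C(C)=O)C(OC)(OC)C=C(O[Si](C)(C)C)C1 | intermediate
13 | 1-[2-heptadecyl-6-methoxy-4-(trimethylsilyloxy)phenyl]ethan-1-one | CCCCCCCCCCCCCCCCCc1cc(O[Si](C)(C)C)cc(OC)c1C(C)=O | intermediate
14 | 1-(2-heptadecyl-4-hydroxy-6-methoxyphenyl)ethan-1-one | CCCCCCCCCCCCCCCCCc1cc(O)cc(OC)c1C(C)=O | intermediate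
15 | 1-[4-(benzyloxy)-2-heptadecyl-6-methoxyphenyl]ethan-1-one | CCCCCCCCCCCCCCCCCc1cc(OCc2ccccc2)cc(OC)c1C(C)=O | intermediate
16 | 4-(benzyloxy)-2-heptadecyl-6-methoxyphenyl acetate | CCCCCCCCCCCCCCCCCc1cc(OCc2ccccc2)cc(OC)c1OC(C)=O | intermediate
17 | 4-(benzyloxy)-2-heptadecyl-6-methoxyphenol | CCCCCCCCCCCCCCCCCc1cc(OCc2ccccc2)cc(OC)c1O | intermediate
18 | 5-(benzyloxy)-1-heptadecyl-2,3-dimethoxybenzene | CCCCCCCCCCCCCCCCCc1cc(OCc2ccccc2)cc(OC)c1OC | intermediate
19 | 3-heptadecyl-4,5-dimethoxyphenol | CCCCCCCCCCCCCCCCCc1cc(O)cc(OC)c1OC | target

**Step count**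
Total: 10 steps. Longest linear sequence: 8 steps (steps 3, 4, 5, 6, 7, 8, 9, 10, from acetyl chloride and 1,1-dichloroethene); the ynone branch (steps 1 and 2) joins at step 6.

**Steps most likely to fail**

1) Step 6, the cycloaddition. Addition to the beta-alkylated, acetyl-bearing triple bond may be slow enough that thermal decomposition or adventitious hydrolysis of the ketene acetal diene, or silyl transfer to the enolisable acetyl group, outruns ring formation. The fallback replaces acetyl by the smaller, more strongly activating, non-enolisable formyl group and changes the later carbon-to-oxygen exchange to match. It sets out from acetylide 4, which is quenched with DMF and then buffered aqueous KH2PO4 to give icos-2-ynal F1. Heating F1 with diene 11 in toluene at 60–80 °C should give the cycloadduct 2-heptadecyl-6,6-dimethoxy-4-(trimethylsilyloxy)cyclohexa-1,4-diene-1-carbaldehyde F2, which loses methanol to 2-heptadecyl-6-methoxy-4-(trimethylsilyloxy)benzaldehyde F3. Dilute HCl in THF then gives 2-heptadecyl-4-hydroxy-6-methoxybenzaldehyde F4. Benzylation (BnBr, K2CO3, DMF) gives 4-(benzyloxy)-2-heptadecyl-6-methoxybenzaldehyde F5. A Dakin-type Baeyer–Villiger oxidation with mCPBA in CH2Cl2 should then give 4-(benzyloxy)-2-heptadecyl-6-methoxyphenyl formate F6. Methanolysis of F6 with K2CO3 in degassed MeOH gives phenol 17, where the route is rejoined; methylation as in the second half of step 9 leads to 18.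

2) Step 8, the Baeyer–Villiger oxidation. Peracid attack on the electron-rich, trisubstituted ring (hydroxylation and quinone formation) may compete with the slow addition to the hindered, twisted carbonyl group. The fallback exchanges carbon for oxygen by a cationic hydroperoxide rearrangement instead, setting out from ketone 15. Reduction with LiAlH4 in THF at 0 °C should give racemic 1-[4-(benzyloxy)-2-heptadecyl-6-methoxyphenyl]ethan-1-ol F7. Treatment with aqueous H2O2 and catalytic TsOH in THF at 0 °C ionises F7 to a stabilised benzylic cation, which is captured as 5-(benzyloxy)-1-heptadecyl-2-(1-hydroperoxyethyl)-3-methoxybenzene F8. Acid-induced aryl migration from carbon to oxygen (Hock rearrangement) and hydrolysis of the resulting hemiacetal then release phenol 17, where the route is rejoined.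

3) Step 9, the one-flask acetate cleavage and methylation. The electron-rich phenoxide generated in basic methanol may be air-oxidised to quinonoid products before it is alkylated. The fallback avoids any phenoxide, setting out from acetate 16. Hydrazinolysis (N2H4·H2O, THF–MeOH, rt) removes the acetyl group under nearly neutral conditions, and phenol 17 is isolated. It is then methylated by a Mitsunobu reaction (MeOH, PPh3, diisopropyl azodicarboxylate, THF), a redox condensation in place of base and alkyl halide, which returns to the route at 18.

**Further compounds**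
F1 | step 6 | icos-2-ynal | CCCCCCCCCCCCCCCCCC#CC=O
F2 | step 6 | 2-heptadecyl-6,6-dimethoxy-4-(trimethylsilyloxy)cyclohexa-1,4-diene-1-carbaldehyde | CCCCCCCCCCCCCCCCCC1=C(C=O)C(OC)(OC)C=C(O[Si](C)(C)C)C1
F3 | step 6 | 2-heptadecyl-6-methoxy-4-(trimethylsilyloxy)benzaldehyde | CCCCCCCCCCCCCCCCCc1cc(O[Si](C)(C)C)cc(OC)c1C=O
F4 | step 6 | 2-heptadecyl-4-hydroxy-6-methoxybenzaldehyde | CCCCCCCCCCCCCCCCCc1cc(O)cc(OC)c1C=O
F5 | step 6 | 4-(benzyloxy)-2-heptadecyl-6-methoxybenzaldehyde | CCCCCCCCCCCCCCCCCc1cc(OCc2ccccc2)cc(OC)c1C=O
F6 | step 6 | 4-(benzyloxy)-2-heptadecyl-6-methoxyphenyl formate | CCCCCCCCCCCCCCCCCc1cc(OCc2ccccc2)cc(OC)c1OC=O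
F7 | step 8 | 1-[4-(benzyloxy)-2-heptadecyl-6-methoxyphenyl]ethan-1-ol (racemic) | CCCCCCCCCCCCCCCCCc1cc(OCc2ccccc2)cc(OC)c1C(C)O
F8 | step 8 | 5-(benzyloxy)-1-heptadecyl-2-(1-hydroperoxyethyl)-3-methoxybenzene (racemic) | CCCCCCCCCCCCCCCCCc1cc(OCc2ccccc2)cc(OC)c1C(C)OO
F0 | step 9 | none | none
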